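Agehoustin B is disconnected at ring C into a ring A acetophenone and a ring B benzoate, and ring B is itself assembled from two open-chain esters that each deliver three ring carbons. The feature used is the pattern of ring B: oxygen on the contiguous carbons C2'–C5', hydrogen on C6' and carbon on C1'. Methyl 4-methoxy-3-oxobutanoate (1) supplies C1'–C3' and, made from methyl methoxyacetate (2), the enamino ester 3 supplies C4'–C6', each carbon already at its final oxidation level. One methoxide-mediated operation forms C1'–C6' and C3'–C4' and gives the aromatic resorcylate. O-Methylation, Claisen condensation with the acetophenone from 3,4,5-trimethoxyphenol and acid cyclodehydration then complete ring C.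

Key step: step 2

Remark: ring B locants follow flavone numbering (C1' is bonded to C2 of ring C); 4 is drawn as the neutral C–H acid of the sodium dienolate that is actually present in the flask.

Step 1
Reactants: 2 methyl methoxyacetate
Product: 3 methyl (Z)-3-(dimethylamino)-2-methoxyacrylate
Conditions: tert-butoxybis(dimethylamino)methane (1.3 equiv), neat, 100 °C; distil
Reagents that add atoms: tert-butoxybis(dimethylamino)methane, CN(C)C(OC(C)(C)C)N(C)C
Why: Bredereck aminomethylenation of an ester, in which the reagent ionises to a formamidinium tert-butoxide pair, the alkoxide deprotonates the α-CH2 of 2, the enolate adds to the formamidinium carbon (the future C6') and loss of dimethylamine gives the push–pull enamino ester, which should settle as the Z isomer with NMe2 trans to the ester group.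

Step 2
Reactants: 1 methyl 4-methoxy-3-oxobutanoate; 3 methyl (Z)-3-(dimethylamino)-2-methoxyacrylate
Product: 5 methyl 2,4-dihydroxy-3,5-dimethoxybenzoate, via open-chain dienolate adduct 4 (not isolated)
Conditions: NaOMe (3 equiv), MeOH, 0 °C → reflux, N2 sweep; then aq. HCl, 0 °C
Reagents that add atoms: none
Why: NaOMe converts 1 into its enolate, whose doubly activated C1' adds to the aminomethylene carbon C6' of 3 and expels dimethylamine (addition–elimination at a push–pull alkene), giving the delocalised dienolate 4, which rotates freely about C5'–C6'; methoxide then reversibly removes a proton from C3', this carbanion acylates itself at the ester carbon C4' with loss of methoxide, and tautomerisation of the cyclohexadienone gives the bis-phenoxide of 5, set free on acidification. The closest known reactions are the Michael (addition–elimination)/Dieckmann [3+3] benzannulations by which acetonedicarboxylates and alkoxymethylene or alkynoate esters give resorcylates, and the methoxide-mediated Claisen acylation at the CH2OMe carbon of 2-(aminomethylene)-4-methoxyacetoacetates. Ring B closes by a 6-exo-trig (enolate-exo) attack of C3' on the C4' carbonyl, and no stereocentre is formed. The step needs C1' and not C3' to take C6', which is secured by working with the monoanion of 1, in which only the carbon between the two carbonyl groups is nucleophilic. It also needs C- and not O-acylation at C4', which is secured thermodynamically: a 2-pyranone formed through the ketone oxygen is reopened by the excess methoxide, whereas the aromatic bis-phenoxide is an irreversible sink. Because every ester is a methyl ester and the base is methoxide, transesterification changes nothing, and since each ring carbon already carries the oxygen or hydrogen it needs, no oxidation has to follow.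

Step 3
Reactants: 5 methyl 2,4-dihydroxy-3,5-dimethoxybenzoate
Product: 6 methyl 2,3,4,5-tetramethoxybenzoate
Conditions: MeI (4 equiv), K2CO3 (4 equiv), DMF, 50 °C
Reagents that add atoms: iodomethane, CI
Why: Williamson ether synthesis, in which carbonate deprotonates both phenols and excess MeI in DMF should methylate even the hydrogen-bonded 2-OH, while C6' (meta to both phenoxide oxygens) is not nucleophilic and the methyl ester is inert.

Step 4
Reactants: 7 3,4,5-trimethoxyphenol
Product: 8 1-(6-hydroxy-2,3,4-trimethoxyphenyl)ethan-1-one
Conditions: AcOH, BF3·OEt2 (3 equiv), 90 °C; then H2O, 60 °C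
Reagents that add atoms: acetic acid, CC(=O)O
Why: Friedel–Crafts acylation promoted by BF3, which should go ortho to the hydroxyl at one of the two equivalent open positions (C2 or C6) and stop there because the product ketone is held as a deactivating difluoroboron chelate until the aqueous work-up releases 8.

Step 5
Reactants: 8 1-(6-hydroxy-2,3,4-trimethoxyphenyl)ethan-1-one; 6 methyl 2,3,4,5-tetramethoxybenzoate
Product: 9 1-(6-hydroxy-2,3,4-trimethoxyphenyl)-3-(2,3,4,5-tetramethoxyphenyl)propane-1,3-dione
Conditions: 8, LiN(SiMe3)2 (3.5 equiv), THF, −78 → −10 °C; then 6, −78 °C → rt; aq. HCl
Reagents that add atoms: none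
Why: Crossed Claisen condensation, in which the enolate carbon of the doubly lithiated 8 (phenolate and enolate) acylates on the non-enolisable ester 6, helped by lithium chelation between its carbonyl and 2-methoxy group, and deprotonation of the resulting 1,3-diketone by the excess base drives the equilibrium.

Step 6
Reactants: 9 1-(6-hydroxy-2,3,4-trimethoxyphenyl)-3-(2,3,4,5-tetramethoxyphenyl)propane-1,3-dione
Product: 10 Agehoustin B
Conditions: AcOH, H2SO4 (cat.), 95 °C
Reagents that add atoms: none
Why: Acid-catalysed cyclodehydration of an o-hydroxyaryl 1,3-diketone (the closing stage of a Baker–Venkataraman-type flavone synthesis), in which the only free phenol adds to the aroyl carbonyl and loss of water gives the aromatic γ-pyrone, under catalytic acid that should leave all seven aryl methyl ethers intact.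

Compound list
1 | methyl 4-methoxy-3-oxobutanoate | COCC(=O)CC(=O)OC | starting material
2 | methyl methoxyacetate | COCC(=O)OC | starting material
3 | methyl (Z)-3-(dimethylamino)-2-methoxyacrylate | CN(C)/C=C(\OC)C(=O)OC | intermediate
4 | dimethyl (2E)-2-methoxy-4-(methoxyacetyl)pent-2-enedioate, present as its sodium dienolate in which C4 is planar and the 2Z and 2E arrangements interconvert; drawn in the 2E geometry that cyclises; not isolated | COCC(=O)C(C(=O)OC)/C=C(/OC)C(=O)OC | intermediate
5 | methyl 2,4-dihydroxy-3,5-dimethoxybenzoate | COC(=O)c1cc(OC)c(O)c(OC)c1O | intermediate
6 | methyl 2,3,4,5-tetramethoxybenzoate | COC(=O)c1cc(OC)c(OC)c(OC)c1OC | intermediate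
7 | 3,4,5-trimethoxyphenol | COc1cc(O)cc(OC)c1OC | starting material
8 | 1-(6-hydroxy-2,3,4-trimethoxyphenyl)ethan-1-one | CC(=O)c1c(O)cc(OC)c(OC)c1OC | intermediate
9 | 1-(6-hydroxy-2,3,4-trimethoxyphenyl)-3-(2,3,4,5-tetramethoxyphenyl)propane-1,3-dione | COc1cc(C(=O)CC(=O)c2c(O)cc(OC)c(OC)c2OC)c(OC)c(OC)c1OC | intermediate
10 | Agehoustin B, 5,6,7-trimethoxy-2-(2,3,4,5-tetramethoxyphenyl)-4H-chromen-4-one | COc1cc(-c2cc(=O)c3c(OC)c(OC)c(OC)cc3o2)c(OC)c(OC)c1OC | target

Total step count: 6. Longest linear sequence: 5 steps (steps 1, 2, 3, 5 and 6); step 4 is a one-step side branch.

Steps most likely to fail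

Step 2. The second deprotonation, at C3' of an adduct that is already an anion, may be too unfavourable under methoxide. The sequence could then stall at the open-chain dienolate, drift into lactonisation through the ketone oxygen, or lose the methoxyacetyl group by retro-Claisen cleavage. Slow displacement of the amine at the electron-rich C6' is the other weak point. The fallback separates the two bond formations. Compounds 1 and 3 are heated in AcOH at 90 °C, where the protonated enamino ester is a better electrophile and lactonisation is the expected outcome. This should give the 2-pyranone methyl 3-methoxy-6-(methoxymethyl)-2-oxo-2H-pyran-5-carboxylate F1, which is isolated. F1 already contains the C1'–C6' bond and holds C1' and C4' cis about C5'=C6'. It is then opened with NaOMe (1.05 equiv) in MeOH–THF to the sodium dienolate of 4. After removal of the methanol, C3' is deprotonated outright with LiN(SiMe3)2 (2.2 equiv, THF, −78 → 0 °C), as in the γ-acylation of β-keto ester dianions. Intramolecular acylation at C4' and acidification return to the route at 5.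

Step 5. Acylation of the enolate by an electron-rich, ortho-substituted methyl ester may be sluggish, so that the enolate is quenched unchanged or the condensation stops short of full conversion. The fallback is the Baker–Venkataraman sequence through an activated acyl donor. Ester 6 is saponified (LiOH, aq. THF–MeOH) to 2,3,4,5-tetramethoxybenzoic acid F2. F2 is converted with (COCl)2 and catalytic DMF in CH2Cl2 into 2,3,4,5-tetramethoxybenzoyl chloride F3. F3 acylates the phenol of 8 in pyridine to give 2-acetyl-3,4,5-trimethoxyphenyl 2,3,4,5-tetramethoxybenzoate F4. KOH in pyridine at 50 °C then moves the aroyl group from oxygen to the enolate carbon through a six-membered transition state, returning to the route at 9.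

Step 4. BF3 at 90 °C may cleave the methyl ether that ends up ortho to the new carbonyl, the boron chelate may resist hydrolysis, or a second acylation may occur at the remaining ortho position. The fallback is a Houben–Hoesch acylation. Phenol 7 is treated with MeCN, ZnCl2 and HCl gas in Et2O at 0 °C, which should precipitate 1-(6-hydroxy-2,3,4-trimethoxyphenyl)ethan-1-iminium chloride F5. The protonated imine deactivates the ring against further reaction. Hydrolysis of F5 in hot water returns to the route at 8.

Further compounds
F1 | step 2 | methyl 3-methoxy-6-(methoxymethyl)-2-oxo-2H-pyran-5-carboxylate | COCc1oc(=O)c(OC)cc1C(=O)OC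
F2 | step 5 | 2,3,4,5-tetramethoxybenzoic acid | COc1cc(C(=O)O)c(OC)c(OC)c1OC
F3 | step 5 | 2,3,4,5-tetramethoxybenzoyl chloride | COc1cc(C(=O)Cl)c(OC)c(OC)c1OC
F4 | step 5 | 2-acetyl-3,4,5-trimethoxyphenyl 2,3,4,5-tetramethoxybenzoate | CC(=O)c1c(OC(=O)c2cc(OC)c(OC)c(OC)c2OC)cc(OC)c(OC)c1OC
F5 | step 4 | 1-(6-hydroxy-2,3,4-trimethoxyphenyl)ethan-1-iminium chloride | CC(=[NH2+])c1c(O)cc(OC)c(OC)c1OC.[Cl-]
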